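I decided to hand these flasks over with one time worked out by hand.

    free monomer + monomer in chains → side product (k1 = 0.10 M⁻¹ s⁻¹, Ea1 = 43.0 kJ mol⁻¹)
    free monomer + living end → monomer in chains + living end, rate k2*[living end]*[free monomer] (k2 = 7.8 M⁻¹ s⁻¹, Ea2 = 49.0 kJ mol⁻¹)
    free monomer + initiator → living end + monomer in chains (k3 = 4.2 M⁻¹ s⁻¹, Ea3 = 55.0 kJ mol⁻¹)
    free monomer ⇌ dormant form (K4 = 1.5, k4 = 0.0049 s⁻¹, Ea4 = 80.0 kJ mol⁻¹, ΔH4 = −31.0 kJ mol⁻¹)
    (constants at 20 °C)

all flasks: free monomer 34 mM; initiator 0.68 mM; time 10 min
- midnight: temperature −5 °C
- spring: temperature −30 °C
- summer: temperature 20 °C

* the best flask by amount of monomer in chains, in percent of the free monomer charged; "all alike" if 1.5 percentage points covers them all (midnight / spring / summer / all alike)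
* amount of monomer in chains at the end, in percent of the free monomer charged, midnight
* amount of monomer in chains at the end, in percent of the free monomer charged, spring
* amount of monomer in chains at the end, in percent of the free monomer charged, summer

- in percentages every species weighs as the free monomer in it: one side product counts as two
- constants are those at 20 °C; use the activation energies and enthalpies for any other temperature

For whoever takes over the spring flask: chains start when initiator meets free monomer. Free monomer stands at 34 mM against 0.68 mM of initiator, so the initiator decays pseudo-first-order. I carried its mean life, the start time τ = 12.1 min, which is one over the initiation constant k_i times free monomer, with k_i 100 times smaller here than in the summer flask. This τ is longer than the run of 10 min, so do not add initiator to the spring flask: I expected part of it still unused when you come.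

By time t the started fraction is x = 1 − exp(−t/τ), which gave 56.3 % at the end. Each start puts one monomer in chains, and each living end then adds monomer with the growth constant k_p, 62 times smaller than in summer, over an effective time t − τx. The first round gave 2.76 % of the charge in chains.

That round held free monomer at its charge, so I put the answer back. Averaged over the run, free monomer stands lower by about half of that figure, τ lengthens to 12.3 min, and the second round gave 2.71 %.

In the summer flask τ is 7.00 s, far shorter than the run, and growth by itself takes 3.14 min per e-fold of free monomer, so I put summer ahead of spring. I did not follow its dormant form by hand, nor reckon midnight, so naming summer as best stayed a judgement.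

The forecast named summer, with 30 % at midnight, 2.6 % in spring and 51 % in summer, saying of the spring flask that “initiation itself is barely half done”. The simulation gave 29.6 % at midnight, 2.64 % in spring and 53.6 % in summer, so summer was best.

In the spring flask the initiator's half-life read 8.6 min at the end, beside the 8.53 min from τ and shorter than the run, while free monomer's half-life by chain growth read 5.3 h at 6.77 min, far longer than the run. That flask ended with 44 % of its initiator and 97 % of its free monomer.

Left to 25 min, the spring flask gave by τ a first round of 9.11 %, then a second of 8.58 % in chains, with 13.9 % of the initiator left. The computed flask held 8.13 % in chains and 14 % of the initiator.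

(The rate constants are assumed; the result is computed.)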